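**Plan**

- Numbering (cembrane): C1 = C(iPr)–O, C2=C3 = E-alkene, C4 = C(Me)OH, C6 = C=O, C8 = CHMe, C11 = CHOAc, C12 = C(Me)–O, C13/C14 = the oxolane CH2 groups. The retrosynthesis first takes the C6 ketone back to a C5=C6 alkene and cuts it (ring-closing metathesis), then cuts the oxolane at C1–C14 and O–C12 in one stroke.
- Enabling feature: in the oxolane O–C1–C14–C13–C12 the oxygen sits on C1, which can be a ketone carbon; C13 and C14 are bare CH2 groups; C12 has the oxygenated C11 as its neighbour. The ring is therefore the sum of a C1=O unit and a C14(−)–C13–C12(+) unit, i.e. an 11,12-epoxide carrying a metallated C14 (formal (3+2) annulation).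
- Forward: (S)-citronellal gives epoxy iodide 8 (C6–C14); (E)-3-methylpent-2-en-4-yn-1-ol gives enone 15 (C1–C5). Step 12 joins them and closes the oxolane; acetylation, desilylation, RCM (14-membered ring) and Wacker oxidation finish the route.
- Stereochemistry: C8 is bought. C11/C12 come from a Shi epoxide, with C12 inverted on ring closure. C4 comes from a Sharpless epoxidation and reductive opening. C1 is set by the catalyst in step 12. The 2E alkene comes from syn-hydrozirconation.

Key step: step 12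

Remark: the sense of induction of the ligand in step 12 is an assumption. The antipode to be used is the one that delivers the alkyl group to the Re face of 15 (C=O; alkenyl ranked above isopropyl), i.e. the one that would give (R)-2-phenylbutan-2-ol from acetophenone and diethylzinc; this is to be confirmed on a model ketone.
Remark: the new C5=C6 alkene of 21 is carried as an E/Z mixture, because both isomers should give the same ketone.
Remark: alcohol 12 is volatile and is carried as an ether solution.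

**Route**

Step 1
Reactants: 1 (S)-citronellal
Product: 2 (4S)-4,8-dimethylnona-1,7-diene
Conditions: Ph3PCH3Br, KOtBu, THF, 0 °C to rt
Reagents that add atoms: methyltriphenylphosphonium bromide C[P+](c1ccccc1)(c1ccccc1)c1ccccc1.[Br-]
Why: Wittig methylenation of the aldehyde; the stereocentre is β to the carbonyl and is not touched.

Step 2
Reactants: 2 (4S)-4,8-dimethylnona-1,7-diene
Product: 3 (2E,6S)-2,6-dimethylnona-2,8-dien-1-ol
Conditions: SeO2 (cat.), t-BuOOH, salicylic acid (cat.), CH2Cl2, rt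
Reagents that add atoms: tert-butyl hydroperoxide CC(C)(C)OO (oxygen relayed by catalytic selenium dioxide O=[Se]=O)
Why: Riley allylic oxidation (ene reaction, then [2,3]-shift) should hydroxylate the E-methyl group of the trisubstituted alkene, which is far more reactive than the monosubstituted alkene.

Step 3
Reactants: 3 (2E,6S)-2,6-dimethylnona-2,8-dien-1-ol
Product: 4 (2E,6S)-1-bromo-2,6-dimethylnona-2,8-diene
Conditions: CBr4, PPh3, CH2Cl2, 0 °C
Reagents that add atoms: carbon tetrabromide BrC(Br)(Br)Br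
Why: Appel bromination of the primary allylic alcohol should proceed by SN2 displacement with the E geometry retained.

Step 4
Reactants: 4 (2E,6S)-1-bromo-2,6-dimethylnona-2,8-diene
Product: 6 (3E,7S)-3,7-dimethyldeca-3,9-dien-1-ol, via alkoxysilane 5 (not isolated)
Conditions: (i-PrO)Me2SiCH2MgCl, Li2CuCl4 (cat.), THF, −20 to 0 °C; then 30% H2O2, KF, KHCO3, THF/MeOH, rt
Reagents that add atoms: [(propan-2-yloxy)dimethylsilyl]methylmagnesium chloride CC(C)O[Si](C)(C)C[Mg]Cl; hydrogen peroxide OO
Why: Copper-catalysed α-coupling of the allylic bromide with the silylmethyl Grignard reagent adds C14 with the E-alkene retained, and Tamao oxidation turns C–Si into C–OH.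

Step 5
Reactants: 6 (3E,7S)-3,7-dimethyldeca-3,9-dien-1-ol
Product: 7 2-[(2R,3R)-2-methyl-3-[(3S)-3-methylhex-5-en-1-yl]oxiran-2-yl]ethan-1-ol
Conditions: D-fructose-derived Shi ketone (30 mol %), Oxone, K2CO3, Bu4NHSO4, MeCN/dimethoxymethane/aq. borate buffer (pH 10.5), 0 °C
Reagents that add atoms: Oxone (potassium peroxymonosulfate) [K+].[O-]S(=O)(=O)OO
Why: Shi asymmetric epoxidation; the chiral dioxirane should attack only the trisubstituted E-alkene through the spiro transition state and set C11 and C12 as (R,R), while the monosubstituted alkene stays.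

Step 6
Reactants: 7 2-[(2R,3R)-2-methyl-3-[(3S)-3-methylhex-5-en-1-yl]oxiran-2-yl]ethan-1-ol
Product: 8 (2R,3R)-2-(2-iodoethyl)-2-methyl-3-[(3S)-3-methylhex-5-en-1-yl]oxirane
Conditions: PPh3, I2, imidazole, CH2Cl2, 0 °C, dark
Reagents that add atoms: iodine II
Why: Appel iodination of the primary alcohol under imidazole buffering should leave the trisubstituted epoxide intact.

Step 7
Reactants: 9 (2E)-3-methylpent-2-en-4-yn-1-ol
Product: 10 [(2S,3S)-3-ethynyl-3-methyloxiran-2-yl]methanol
Conditions: Ti(OiPr)4 (10 mol %), L-(+)-diisopropyl tartrate (12 mol %), t-BuOOH, 4 Å MS, CH2Cl2, −20 °C; non-aqueous work-up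
Reagents that add atoms: tert-butyl hydroperoxide CC(C)(C)OO
Why: Sharpless asymmetric epoxidation; the L-(+)-tartrate catalyst selects the alkene face and thereby sets the configuration of the future C4.

Step 8
Reactants: 10 [(2S,3S)-3-ethynyl-3-methyloxiran-2-yl]methanol
Product: 11 (2S,3R)-2-ethynyl-3-(iodomethyl)-2-methyloxirane
Conditions: PPh3, I2, imidazole, Et2O/MeCN, 0 °C
Reagents that add atoms: iodine II
Why: Appel iodination of the primary alcohol; the epoxide carbons are not involved.

Step 9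
Reactants: 11 (2S,3R)-2-ethynyl-3-(iodomethyl)-2-methyloxirane
Product: 12 (3R)-3-methylpent-1-en-4-yn-3-ol
Conditions: Zn dust, AcOH, Et2O, 0 °C
Reagents that add atoms: none
Why: Zinc-mediated reductive β-elimination of the 2,3-epoxy iodide breaks only the C–O bond at the secondary carbon, so the quaternary carbinol keeps its configuration.

Step 10
Reactants: 12 (3R)-3-methylpent-1-en-4-yn-3-ol
Product: 13 triethyl{[(3R)-3-methylpent-1-en-4-yn-3-yl]oxy}silane
Conditions: TESOTf, 2,6-lutidine, CH2Cl2, −78 to 0 °C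
Reagents that add atoms: triethylsilyl trifluoromethanesulfonate CC[Si](CC)(CC)OS(=O)(=O)C(F)(F)F
Why: Silylation of the tertiary alcohol removes the acidic proton before the organometallic steps.

Step 11
Reactants: 13 triethyl{[(3R)-3-methylpent-1-en-4-yn-3-yl]oxy}silane
Product: 15 (4E,6R)-2,6-dimethyl-6-(triethylsilyloxy)octa-4,7-dien-3-one, via alkenylzirconocene 14 (not isolated)
Conditions: Cp2Zr(H)Cl, CH2Cl2, rt; then isobutyryl chloride, CuBr·SMe2 (cat.), THF, rt
Reagents that add atoms: isobutyryl chloride CC(C)C(=O)Cl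
Why: Syn-hydrozirconation of the terminal alkyne (faster than that of the hindered vinyl group) puts zirconium on the terminal carbon, and copper-catalysed acylation with retention gives the E-enone.

Step 12
Reactants: 8 (2R,3R)-2-(2-iodoethyl)-2-methyl-3-[(3S)-3-methylhex-5-en-1-yl]oxirane; 15 (4E,6R)-2,6-dimethyl-6-(triethylsilyloxy)octa-4,7-dien-3-one
Product: 18 (1R,4S)-4-methyl-1-[(2S,5S)-2-methyl-5-[(1E,3R)-3-methyl-3-(triethylsilyloxy)penta-1,4-dien-1-yl]-5-(propan-2-yl)oxolan-2-yl]hept-6-en-1-ol, via dialkylzinc 16 (not isolated), via titanium alkoxide 17 (not isolated)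
Conditions: 8 (3 equiv), Et2Zn, CuI (cat.), 50 °C, then volatiles removed in vacuo; 15 (1 equiv), Ti(OiPr)4 (1.2 equiv), trans-1,2-bis(2-hydroxycamphor-10-sulfonamido)cyclohexane ligand (10 mol %), toluene, 25 to 45 °C; aq. NH4Cl
Reagents that add atoms: none
Why: Proposed new method: iodine–zinc exchange should turn 8 into the dialkylzinc 16, whose primary C–Zn bond is not expected to attack its own trisubstituted epoxide; the chiral titanium bis(sulfonamide) diolate should then transfer the alkyl group 1,2 to the Re face of the titanium-bound enone 15 to give the tertiary titanium alkoxide 17, which opens the Lewis-acid-activated epoxide at its tertiary carbon with inversion, so that C1–C14 and O–C12 form in one flask as a formal (3+2) annulation of a C=O with a C14(−)/C12(+) three-carbon unit. The closest known reaction types are the titanium-catalysed asymmetric 1,2-addition of functionalised dialkylzincs to α,β-unsaturated ketones and the acid- or titanium-promoted cyclisation of γ,δ-epoxy alcohols to 2,2,5,5-tetrasubstituted oxolanes. The oxolane closes in the 5-exo-tet mode and no other ring is formed. C1 (S) is set by the ligand (catalyst control, since the stereocentres of 16 are remote), C12 (S) by stereospecific inversion of the (12R)-epoxide carbon, and C11 (R) is carried over unchanged from the epoxide. The step needs 1,2- over 1,4-addition (secured by the hard alkyltitanium nucleophile), Re-face selectivity at the ketone (secured by the choice of ligand antipode, with the conjugated alkenyl group differentiated from isopropyl) and attack at C12 over C11 (secured because 5-exo closure and the more substituted, better cation-stabilising carbon coincide).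

Step 13
Reactants: 18 (1R,4S)-4-methyl-1-[(2S,5S)-2-methyl-5-[(1E,3R)-3-methyl-3-(triethylsilyloxy)penta-1,4-dien-1-yl]-5-(propan-2-yl)oxolan-2-yl]hept-6-en-1-ol
Product: 19 (1R,4S)-4-methyl-1-[(2S,5S)-2-methyl-5-[(1E,3R)-3-methyl-3-(triethylsilyloxy)penta-1,4-dien-1-yl]-5-(propan-2-yl)oxolan-2-yl]hept-6-en-1-yl acetate
Conditions: Ac2O, Et3N, DMAP (cat.), CH2Cl2, rt
Reagents that add atoms: acetic anhydride CC(=O)OC(C)=O
Why: DMAP-catalysed acetylation of the only free hydroxyl (C11), with the tertiary alcohol still masked.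

Step 14
Reactants: 19 (1R,4S)-4-methyl-1-[(2S,5S)-2-methyl-5-[(1E,3R)-3-methyl-3-(triethylsilyloxy)penta-1,4-dien-1-yl]-5-(propan-2-yl)oxolan-2-yl]hept-6-en-1-yl acetate
Product: 20 (1R,4S)-1-[(2S,5S)-5-[(1E,3R)-3-hydroxy-3-methylpenta-1,4-dien-1-yl]-2-methyl-5-(propan-2-yl)oxolan-2-yl]-4-methylhept-6-en-1-yl acetate
Conditions: HF·pyridine, pyridine, THF, 0 °C to rt
Reagents that add atoms: none
Why: Buffered fluoride cleavage of the Si–O bond should spare the acetate and the acid-sensitive bis-allylic tertiary alcohol.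

Step 15
Reactants: 20 (1R,4S)-1-[(2S,5S)-5-[(1E,3R)-3-hydroxy-3-methylpenta-1,4-dien-1-yl]-2-methyl-5-(propan-2-yl)oxolan-2-yl]-4-methylhept-6-en-1-yl acetate
Product: 21 (1S,2E,4R,8S,11R,12S)-4-hydroxy-1,12-epoxycembra-2,5-dien-11-yl acetate
Conditions: Grubbs second-generation catalyst (10 mol %), CH2Cl2 (1 mM), 40 °C
Reagents that add atoms: none
Why: Ring-closing metathesis of the two monosubstituted alkenes should close the 14-membered ring at C5=C6; the free tertiary allylic hydroxyl assists, and the C2=C3 alkene between two quaternary carbons is inert.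

Step 16
Reactants: 21 (1S,2E,4R,8S,11R,12S)-4-hydroxy-1,12-epoxycembra-2,5-dien-11-yl acetate
Product: 22 (1S,2E,4R,8S,11R,12S)-4-hydroxy-6-oxo-1,12-epoxycembr-2-en-11-yl acetate
Conditions: Pd(Quinox)Cl2 (10 mol %), AgSbF6 (25 mol %), 70% aq. t-BuOOH, CH2Cl2, 0 °C to rt
Reagents that add atoms: tert-butyl hydroperoxide CC(C)(C)OO
Why: Peroxide-mediated Wacker oxidation of the internal alkene should place the oxygen on C6, distal to the electron-withdrawing allylic C4–O bond, and give the β-hydroxy ketone; the shielded C2=C3 alkene should not react.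

**Compound list**

1 | (S)-citronellal, (3S)-3,7-dimethyloct-6-enal | C[C@H](CC=O)CCC=C(C)C | starting material
2 | (4S)-4,8-dimethylnona-1,7-diene | C[C@H](CC=C)CCC=C(C)C | intermediate
3 | (2E,6S)-2,6-dimethylnona-2,8-dien-1-ol | C[C@H](CC=C)CC/C=C(\C)CO | intermediate
4 | (2E,6S)-1-bromo-2,6-dimethylnona-2,8-diene | C[C@H](CC=C)CC/C=C(\C)CBr | intermediate
5 | [(3E,7S)-3,7-dimethyldeca-3,9-dien-1-yl]dimethyl(propan-2-yloxy)silane | C[C@H](CC=C)CC/C=C(\C)CC[Si](C)(C)OC(C)C | intermediate
6 | (3E,7S)-3,7-dimethyldeca-3,9-dien-1-ol | C[C@H](CC=C)CC/C=C(\C)CCO | intermediate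
7 | 2-[(2R,3R)-2-methyl-3-[(3S)-3-methylhex-5-en-1-yl]oxiran-2-yl]ethan-1-ol | OCC[C@@]1(C)O[C@@H]1CC[C@H](C)CC=C | intermediate
8 | (2R,3R)-2-(2-iodoethyl)-2-methyl-3-[(3S)-3-methylhex-5-en-1-yl]oxirane | ICC[C@@]1(C)O[C@@H]1CC[C@H](C)CC=C | intermediate
9 | (2E)-3-methylpent-2-en-4-yn-1-ol | C#C/C(C)=C/CO | starting material
10 | [(2S,3S)-3-ethynyl-3-methyloxiran-2-yl]methanol | OC[C@@H]1O[C@@]1(C)C#C | intermediate
11 | (2S,3R)-2-ethynyl-3-(iodomethyl)-2-methyloxirane | IC[C@@H]1O[C@@]1(C)C#C | intermediate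
12 | (3R)-3-methylpent-1-en-4-yn-3-ol | C#C[C@](C)(O)C=C | intermediate
13 | triethyl{[(3R)-3-methylpent-1-en-4-yn-3-yl]oxy}silane | C#C[C@](C)(O[Si](CC)(CC)CC)C=C | intermediate
14 | chlorobis(cyclopentadienyl)[(1E,3R)-3-methyl-3-(triethylsilyloxy)penta-1,4-dien-1-yl]zirconium | Cl[Zr](/C=C/[C@](C)(O[Si](CC)(CC)CC)C=C)(C1C=CC=C1)C1C=CC=C1 | intermediate
15 | (4E,6R)-2,6-dimethyl-6-(triethylsilyloxy)octa-4,7-dien-3-one | CC(C)C(=O)/C=C/[C@](C)(O[Si](CC)(CC)CC)C=C | intermediate
16 | bis{2-[(2R,3R)-2-methyl-3-[(3S)-3-methylhex-5-en-1-yl]oxiran-2-yl]ethyl}zinc | C=CC[C@@H](C)CC[C@H]1O[C@]1(C)CC[Zn]CC[C@@]1(C)O[C@@H]1CC[C@H](C)CC=C | intermediate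
17 | tri(propan-2-yloxy)titanium alkoxide of (3S,4E,6R)-2,6-dimethyl-3-{2-[(2R,3R)-2-methyl-3-[(3S)-3-methylhex-5-en-1-yl]oxiran-2-yl]ethyl}-6-(triethylsilyloxy)octa-4,7-dien-3-ol | CC(C)O[Ti](OC(C)C)(OC(C)C)O[C@](C(C)C)(CC[C@@]1(C)O[C@@H]1CC[C@H](C)CC=C)/C=C/[C@](C)(O[Si](CC)(CC)CC)C=C | intermediate
18 | (1R,4S)-4-methyl-1-[(2S,5S)-2-methyl-5-[(1E,3R)-3-methyl-3-(triethylsilyloxy)penta-1,4-dien-1-yl]-5-(propan-2-yl)oxolan-2-yl]hept-6-en-1-ol | C=CC[C@@H](C)CC[C@@H](O)[C@]1(C)CC[C@](O1)(C(C)C)/C=C/[C@](C)(O[Si](CC)(CC)CC)C=C | intermediate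
19 | (1R,4S)-4-methyl-1-[(2S,5S)-2-methyl-5-[(1E,3R)-3-methyl-3-(triethylsilyloxy)penta-1,4-dien-1-yl]-5-(propan-2-yl)oxolan-2-yl]hept-6-en-1-yl acetate | CC(=O)O[C@H](CC[C@H](C)CC=C)[C@]1(C)CC[C@](O1)(C(C)C)/C=C/[C@](C)(O[Si](CC)(CC)CC)C=C | intermediate
20 | (1R,4S)-1-[(2S,5S)-5-[(1E,3R)-3-hydroxy-3-methylpenta-1,4-dien-1-yl]-2-methyl-5-(propan-2-yl)oxolan-2-yl]-4-methylhept-6-en-1-yl acetate | CC(=O)O[C@H](CC[C@H](C)CC=C)[C@]1(C)CC[C@](O1)(C(C)C)/C=C/[C@](C)(O)C=C | intermediate
21 | (1S,2E,4R,8S,11R,12S)-4-hydroxy-1,12-epoxycembra-2,5-dien-11-yl acetate (5,6-alkene E/Z) | CC(=O)O[C@@H]1CC[C@H](C)CC=C[C@@](C)(O)/C=C/[C@@]2(C(C)C)CC[C@]1(C)O2 | intermediate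
22 | (1S,2E,4R,8S,11R,12S)-4-hydroxy-6-oxo-1,12-epoxycembr-2-en-11-yl acetate (CNP0131678.1) | CC(=O)O[C@@H]1CC[C@H](C)CC(=O)C[C@@](C)(O)/C=C/[C@@]2(C(C)C)CC[C@]1(C)O2 | target

**Step count**

Total: 16 steps. Longest linear sequence: 11 steps (steps 1–6 and 12–16).

**Steps most likely to fail**

Step 12. Three things may go wrong. The epoxide may be consumed before the C–C bond forms, either by attack of the organometallic on its own epoxide during the iodine–zinc exchange or by Lewis-acid opening. The alkyl transfer to the branched enone may be slow, and the facial selectivity at C1 may then erode. The protocol also consumes two alkyl groups of 8 per ketone. The fallback separates the two bond formations and uses known chemistry; it sets out from 6 and 15 and comes back at 18. Appel iodination of 6 (PPh3, I2, imidazole) should give (4S,7E)-10-iodo-4,8-dimethyldeca-1,7-diene F1. Iodine–zinc exchange (Et2Zn, cat. CuI) should give bis[(3E,7S)-3,7-dimethyldeca-3,9-dien-1-yl]zinc F2, an epoxide-free functionalised dialkylzinc of the established kind. Its titanium/bis(sulfonamide) diol-catalysed 1,2-addition to 15 should give (3S,4E,6R)-3-[(3E,7S)-3,7-dimethyldeca-3,9-dien-1-yl]-2,6-dimethyl-6-(triethylsilyloxy)octa-4,7-dien-3-ol F3. Shi epoxidation of its only trisubstituted alkene should give (3S,4E,6R)-2,6-dimethyl-3-{2-[(2R,3R)-2-methyl-3-[(3S)-3-methylhex-5-en-1-yl]oxiran-2-yl]ethyl}-6-(triethylsilyloxy)octa-4,7-dien-3-ol F4, which should close to 18 with catalytic camphorsulfonic acid. If the facial selectivity at C1 is still poor, the C1 epimers are separated at the stage of 18, where they are cis- and trans-2,5-disubstituted oxolanes.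

Step 15. The unhindered alkene may oligomerise by cross-metathesis, or the ruthenium carbene may fail to engage the vinyl group on the fully substituted carbinol carbon. The fallback closes the same bond by carbonyl coupling; it sets out from 19 and comes back at 21. Oxidative cleavage of both monosubstituted alkenes (OsO4 cat., NaIO4, 2,6-lutidine; the C2=C3 alkene is shielded) should give the dialdehyde (1R,4S)-4-methyl-1-[(2S,5S)-2-methyl-5-[(1E,3S)-3-methyl-4-oxo-3-(triethylsilyloxy)but-1-en-1-yl]-5-(propan-2-yl)oxolan-2-yl]-6-oxohexyl acetate F5. Intramolecular McMurry coupling under high dilution (TiCl3(DME)1.5, Zn–Cu, DME) should give (1S,2E,4R,8S,11R,12S)-4-(triethylsilyloxy)-1,12-epoxycembra-2,5-dien-11-yl acetate F6. Buffered HF·pyridine then gives 21.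

Step 16. Cationic palladium may ionise or transpose the bis-allylic tertiary alcohol, β-hydroxide elimination may compete, or oxygen may be delivered to C5 instead of C6. The fallback replaces the Wacker oxidation by a sterically controlled hydroboration; it sets out from 21 and comes back at 22. 9-BBN should place boron on C6, the alkene carbon remote from the quaternary C4, and oxidation with sodium perborate should give (1S,2E,4R,8S,11R,12S)-4,6-dihydroxy-1,12-epoxycembr-2-en-11-yl acetate F7 as a mixture of C6 epimers. Dess–Martin periodinane should then oxidise only the secondary C6 alcohol to give 22.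

**Further compounds**

F1 | step 12 | (4S,7E)-10-iodo-4,8-dimethyldeca-1,7-diene | C[C@H](CC=C)CC/C=C(\C)CCI
F2 | step 12 | bis[(3E,7S)-3,7-dimethyldeca-3,9-dien-1-yl]zinc | C[C@H](CC=C)CC/C=C(\C)CC[Zn]CC/C(C)=C/CC[C@H](C)CC=C
F3 | step 12 | (3S,4E,6R)-3-[(3E,7S)-3,7-dimethyldeca-3,9-dien-1-yl]-2,6-dimethyl-6-(triethylsilyloxy)octa-4,7-dien-3-ol | C=CC[C@@H](C)CC/C=C(C)/CC[C@](O)(C(C)C)/C=C/[C@](C)(O[Si](CC)(CC)CC)C=C
F4 | step 12 | (3S,4E,6R)-2,6-dimethyl-3-{2-[(2R,3R)-2-methyl-3-[(3S)-3-methylhex-5-en-1-yl]oxiran-2-yl]ethyl}-6-(triethylsilyloxy)octa-4,7-dien-3-ol | C=CC[C@@H](C)CC[C@H]1O[C@]1(C)CC[C@](O)(C(C)C)/C=C/[C@](C)(O[Si](CC)(CC)CC)C=C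
F5 | step 15 | (1R,4S)-4-methyl-1-[(2S,5S)-2-methyl-5-[(1E,3S)-3-methyl-4-oxo-3-(triethylsilyloxy)but-1-en-1-yl]-5-(propan-2-yl)oxolan-2-yl]-6-oxohexyl acetate | CC(=O)O[C@H](CC[C@H](C)CC=O)[C@]1(C)CC[C@](O1)(C(C)C)/C=C/[C@](C)(O[Si](CC)(CC)CC)C=O
F6 | step 15 | (1S,2E,4R,8S,11R,12S)-4-(triethylsilyloxy)-1,12-epoxycembra-2,5-dien-11-yl acetate | CC(=O)O[C@@H]1CC[C@H](C)CC=C[C@@](C)(O[Si](CC)(CC)CC)/C=C/[C@@]2(C(C)C)CC[C@]1(C)O2
F7 | step 16 | (1S,2E,4R,8S,11R,12S)-4,6-dihydroxy-1,12-epoxycembr-2-en-11-yl acetate | CC(=O)O[C@@H]1CC[C@H](C)CC(O)C[C@@](C)(O)/C=C/[C@@]2(C(C)C)CC[C@]1(C)O2
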